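**Retrosynthetic overview**
- The target is reached from a ring A bromide: Br/Li exchange and CO2 give the acid at ring A C1, and aqueous acid frees the ring B aldehyde from its dimethyl acetal.
- The strategy rests on ring B C1' (ether oxygen) lying between C2' (OH) and C6' (CHO). C1' and C2' are therefore an aryloxyacetyl unit hung on the ring A oxygen by SN2, and ring B is built around it by Michael addition (C3'–C4'), aldol condensation (C1'–C6') and loss of PhSOH.
- The aryloxy β-keto sulfoxide comes from a methyl aryloxyacetate and lithiated methyl phenyl sulfoxide. Ring A comes from 2-bromoresorcinol by C-acylation, para-O-alkylation, ortho-O-methylation, CBS reduction (sets the R centre) and O-methylation.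
- The enone acetal comes from pyruvaldehyde dimethyl acetal and acetaldehyde by aldol addition and dehydration.
- Ring order: ring A is bought; ring B is the only ring formed, in the key step.

Key step: step 9

Remark: methyl phenyl sulfoxide is used as the racemate, so the keto sulfoxide and the two unisolated intermediates of the key step are mixtures of epimers at sulfur and at the transient ring carbons; all of these elements disappear on aromatisation.

**Step 1**
Reactants: 1 2-bromoresorcinol; 2 3-methylbutanoyl chloride
Product: 3 1-(3-bromo-2,4-dihydroxyphenyl)-3-methylbutan-1-one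
Conditions: AlCl3, 1,2-dichloroethane, 0 → 60 °C; then 1 M HCl
Reagents that add atoms: none
Why: Friedel–Crafts acylation (an O-acylation/Fries path converges on the same ketone); C4 and C6 of 1 are equivalent and activated by both hydroxyls while C5 is meta to both, so a single ketone should form.

**Step 2**
Reactants: 3 1-(3-bromo-2,4-dihydroxyphenyl)-3-methylbutan-1-one; 4 methyl bromoacetate
Product: 5 methyl 2-[2-bromo-3-hydroxy-4-(3-methylbutanoyl)phenoxy]acetate
Conditions: K2CO3 (1.1 equiv), 4 (1.05 equiv), acetone, 40 °C
Reagents that add atoms: none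
Why: Williamson ether synthesis; the hydroxyl ortho to the ketone is hydrogen-bonded to the carbonyl and flanked by Br and acyl, so the para hydroxyl should be alkylated selectively with one equivalent of bromide.

**Step 3**
Reactants: 5 methyl 2-[2-bromo-3-hydroxy-4-(3-methylbutanoyl)phenoxy]acetate
Product: 6 methyl 2-[2-bromo-3-methoxy-4-(3-methylbutanoyl)phenoxy]acetate
Conditions: MeI (excess), K2CO3, DMF, 50 °C
Reagents that add atoms: iodomethane (MeI), CI
Why: Williamson O-methylation of the remaining chelated phenol under more forcing conditions; carbonate is too weak to enolise the ketone or the ester.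

**Step 4**
Reactants: 6 methyl 2-[2-bromo-3-methoxy-4-(3-methylbutanoyl)phenoxy]acetate
Product: 7 methyl 2-{2-bromo-4-[(1R)-1-hydroxy-3-methylbutyl]-3-methoxyphenoxy}acetate
Conditions: (S)-Me-CBS oxazaborolidine [(3aS)-1-methyl-3,3-diphenyltetrahydro-1H,3H-pyrrolo[1,2-c][1,3,2]oxazaborole, C18H20BNO] (0.15 equiv), BH3·SMe2 (0.7 equiv), THF, −20 °C; MeOH quench
Reagents that add atoms: none
Why: Corey–Bakshi–Shibata reduction; with the (S)-oxazaborolidine the aryl group is the large substituent and hydride goes to the face that gives the (R)-carbinol (the same sense as acetophenone to (R)-1-phenylethanol), and the ketone is reduced much faster than the ester at this temperature.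

**Step 5**
Reactants: 7 methyl 2-{2-bromo-4-[(1R)-1-hydroxy-3-methylbutyl]-3-methoxyphenoxy}acetate
Product: 8 methyl 2-{2-bromo-3-methoxy-4-[(1R)-1-methoxy-3-methylbutyl]phenoxy}acetate
Conditions: Ag2O (3 equiv), MeI (excess), 4 Å molecular sieves, MeCN, 40 °C, dark
Reagents that add atoms: iodomethane (MeI), CI
Why: Purdie methylation; the conditions are non-basic, so the aryloxyacetate CH2 is not enolised, and the C–O bond at the stereocentre is not broken, so the R configuration is kept.

**Step 6**
Reactants: 8 methyl 2-{2-bromo-3-methoxy-4-[(1R)-1-methoxy-3-methylbutyl]phenoxy}acetate; 9 methyl phenyl sulfoxide (racemic)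
Product: 11 1-{2-bromo-3-methoxy-4-[(1R)-1-methoxy-3-methylbutyl]phenoxy}-3-(benzenesulfinyl)propan-2-one, via lithiated methyl phenyl sulfoxide 10 (not isolated)
Conditions: 9 (2.2 equiv), LiN(iPr)2 (2.2 equiv), THF, −78 °C; then 8, −78 → −40 °C; aq. NH4Cl
Reagents that add atoms: none
Why: Claisen-type acylation of an α-sulfinyl carbanion by a methyl ester; the second equivalent of carbanion deprotonates the β-keto sulfoxide as it forms and so prevents over-addition, and the stabilised carbanion does not exchange with the aryl bromide.

**Step 7**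
Reactants: 12 pyruvaldehyde dimethyl acetal (1,1-dimethoxypropan-2-one); 13 acetaldehyde
Product: 15 4-hydroxy-1,1-dimethoxypentan-2-one (racemic), via lithium enolate 14 (not isolated)
Conditions: LiN(iPr)2, THF, −78 °C; then 13, −78 °C; aq. NH4Cl
Reagents that add atoms: none
Why: directed aldol addition of a preformed kinetic lithium enolate; deprotonation occurs at the methyl group and not at the acetal C–H, and preforming the enolate avoids acetaldehyde self-condensation.

**Step 8**
Reactants: 15 4-hydroxy-1,1-dimethoxypentan-2-one
Product: 17 (E)-1,1-dimethoxypent-3-en-2-one, via mesylate 16 (not isolated)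
Conditions: MsCl, Et3N (3 equiv), CH2Cl2, 0 °C → rt
Reagents that add atoms: none
Why: mesylation followed by E1cB elimination gives the thermodynamically preferred (E)-enone under non-acidic conditions that leave the acetal intact.

**Step 9**
Reactants: 11 1-{2-bromo-3-methoxy-4-[(1R)-1-methoxy-3-methylbutyl]phenoxy}-3-(benzenesulfinyl)propan-2-one; 17 (E)-1,1-dimethoxypent-3-en-2-one
Product: 20 2-{2-bromo-3-methoxy-4-[(1R)-1-methoxy-3-methylbutyl]phenoxy}-3-(dimethoxymethyl)-5-methylphenol, via Michael adduct 18 (not isolated), via sulfinylcyclohexenone 19 (not isolated)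
Conditions: NaOMe (0.2 equiv), 17 (1.3 equiv), MeOH–THF, 0 °C → rt; then solvent switch to toluene, pyridine, 90 °C
Reagents that add atoms: none
Why: Methoxide forms the carbanion at the CH2 between sulfinyl and ketone (future C3'), which adds 1,4 to the β-carbon of 17 (future C4', carrying the methyl) to give 18; reversible enolisation of the aryloxy-bearing CH2 (C1') then lets it attack the electron-poor acetal-bearing ketone (C6'), water is lost to give 19, and thermal syn-elimination of PhSOH across C3'–C4' gives a cyclohexadienone that tautomerises to the phenol. The closest known reaction type is the phenol annulation of β-keto sulfoxides with enones (Michael addition, aldol condensation, sulfoxide elimination). Ring B closes by a 6-(enolendo)-exo-trig aldol, because both carbons of the reacting enolate, C1' and C2', end up in the ring. No lasting stereocentre is created: sulfur, C3', C4' and C6' are transient and are erased on aromatisation, and the R centre on ring A is remote from the reacting sites and inert to methoxide. The step needs Michael addition through C3' and aldol closure through C1'; the far higher acidity of the sulfinyl ketone CH2 secures the first, and ring size secures the second, since closure from C3' or C5' would give four-membered rings and the acetal C–H is too weakly acidic to compete. Bromine in place of a carboxyl derivative at ring A C1 removes the Dieckmann-type closure of the C1' enolate to a benzofuranone, and the pyridine buffer keeps the sulfenic acid from cleaving the acetal.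

**Step 10**
Reactants: 20 2-{2-bromo-3-methoxy-4-[(1R)-1-methoxy-3-methylbutyl]phenoxy}-3-(dimethoxymethyl)-5-methylphenol
Product: 23 6-(2-formyl-6-hydroxy-4-methylphenoxy)-2-methoxy-3-[(1R)-1-methoxy-3-methylbutyl]benzoic acid, via dilithio aryllithium phenoxide 21 (not isolated), via carboxylic acid acetal 22 (not isolated)
Conditions: nBuLi (2.2 equiv), THF, −78 °C; CO2 (dry gas), −78 → 0 °C; then 1 M HCl, THF–H2O, 0 °C → rt
Reagents that add atoms: carbon dioxide, O=C=O; water, O
Why: phenol deprotonation and bromine–lithium exchange give an aryllithium flanked by two oxygens that is carboxylated by CO2, and dilute acid then hydrolyses the aryl dimethyl acetal much faster than it can ionise the benzylic methyl ether on the carboxyl-deactivated ring A, so the R centre should be untouched.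

**Compound list**
1 | 2-bromoresorcinol | Oc1cccc(O)c1Br | starting material
2 | 3-methylbutanoyl chloride | CC(C)CC(=O)Cl | starting material
3 | 1-(3-bromo-2,4-dihydroxyphenyl)-3-methylbutan-1-one | Oc1c(C(=O)CC(C)C)ccc(O)c1Br | intermediate
4 | methyl bromoacetate | COC(=O)CBr | starting material
5 | methyl 2-[2-bromo-3-hydroxy-4-(3-methylbutanoyl)phenoxy]acetate | Oc1c(C(=O)CC(C)C)ccc(OCC(=O)OC)c1Br | intermediate
6 | methyl 2-[2-bromo-3-methoxy-4-(3-methylbutanoyl)phenoxy]acetate | COc1c(C(=O)CC(C)C)ccc(OCC(=O)OC)c1Br | intermediate
7 | methyl 2-{2-bromo-4-[(1R)-1-hydroxy-3-methylbutyl]-3-methoxyphenoxy}acetate | COc1c([C@@H](CC(C)C)O)ccc(OCC(=O)OC)c1Br | intermediate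
8 | methyl 2-{2-bromo-3-methoxy-4-[(1R)-1-methoxy-3-methylbutyl]phenoxy}acetate | COc1c([C@@H](CC(C)C)OC)ccc(OCC(=O)OC)c1Br | intermediate
9 | methyl phenyl sulfoxide (racemic) | CS(=O)c1ccccc1 | starting material
10 | (benzenesulfinyl)methyllithium | [Li]CS(=O)c1ccccc1 | intermediate
11 | 1-{2-bromo-3-methoxy-4-[(1R)-1-methoxy-3-methylbutyl]phenoxy}-3-(benzenesulfinyl)propan-2-one (both sulfur epimers) | COc1c([C@@H](CC(C)C)OC)ccc(OCC(=O)CS(=O)c2ccccc2)c1Br | intermediate
12 | pyruvaldehyde dimethyl acetal (1,1-dimethoxypropan-2-one) | CC(=O)C(OC)OC | starting material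
13 | acetaldehyde | CC=O | starting material
14 | lithium enolate of 1,1-dimethoxypropan-2-one | C=C(O[Li])C(OC)OC | intermediate
15 | 4-hydroxy-1,1-dimethoxypentan-2-one (racemic) | CC(O)CC(=O)C(OC)OC | intermediate
16 | 5,5-dimethoxy-4-oxopentan-2-yl methanesulfonate | CC(CC(=O)C(OC)OC)OS(C)(=O)=O | intermediate
17 | (E)-1,1-dimethoxypent-3-en-2-one | C/C=C/C(=O)C(OC)OC | intermediate
18 | 1-{2-bromo-3-methoxy-4-[(1R)-1-methoxy-3-methylbutyl]phenoxy}-3-(benzenesulfinyl)-7,7-dimethoxy-4-methylheptane-2,6-dione (diastereomer mixture) | COc1c([C@@H](CC(C)C)OC)ccc(OCC(=O)C(S(=O)c2ccccc2)C(C)CC(=O)C(OC)OC)c1Br | intermediate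
19 | 2-{2-bromo-3-methoxy-4-[(1R)-1-methoxy-3-methylbutyl]phenoxy}-6-(benzenesulfinyl)-3-(dimethoxymethyl)-5-methylcyclohex-2-en-1-one (diastereomer mixture) | COc1c([C@@H](CC(C)C)OC)ccc(OC2=C(C(OC)OC)CC(C)C(S(=O)c3ccccc3)C2=O)c1Br | intermediate
20 | 2-{2-bromo-3-methoxy-4-[(1R)-1-methoxy-3-methylbutyl]phenoxy}-3-(dimethoxymethyl)-5-methylphenol | COc1c([C@@H](CC(C)C)OC)ccc(Oc2c(O)cc(C)cc2C(OC)OC)c1Br | intermediate
21 | dilithio species: lithium phenoxide of 20 with lithium in place of bromine | COc1c([C@@H](CC(C)C)OC)ccc(Oc2c(O[Li])cc(C)cc2C(OC)OC)c1[Li] | intermediate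
22 | 6-[2-(dimethoxymethyl)-6-hydroxy-4-methylphenoxy]-2-methoxy-3-[(1R)-1-methoxy-3-methylbutyl]benzoic acid | COc1c([C@@H](CC(C)C)OC)ccc(Oc2c(O)cc(C)cc2C(OC)OC)c1C(=O)O | intermediate
23 | 6-(2-formyl-6-hydroxy-4-methylphenoxy)-2-methoxy-3-[(1R)-1-methoxy-3-methylbutyl]benzoic acid | COc1c([C@@H](CC(C)C)OC)ccc(Oc2c(O)cc(C)cc2C=O)c1C(=O)O | target

**Step count**
Total: 10 steps. Longest linear sequence: 8 steps (steps 1–6, 9, 10); steps 7 and 8 form the enone branch.

**Steps most likely to fail**

1. Step 9 (annulation). The Michael adduct may stall or revert before the aryloxy-bearing carbon closes onto the acetal ketone, the enone may oligomerise under base, or the acetal may be lost during sulfenic acid elimination. The fallback sets out from 11 and swaps the three-carbon partner for one whose acceptor carbonyl is non-enolisable and more electrophilic. Methyl (E)-2-oxopent-3-enoate F1 (from dimethyl oxalate and MeCH=CHMgBr at −78 °C) would be combined with 11 under the same NaOMe/heat sequence to give methyl 2-{2-bromo-3-methoxy-4-[(1R)-1-methoxy-3-methylbutyl]phenoxy}-3-hydroxy-5-methylbenzoate F2. Reduction with iBu2AlH should give 2-{2-bromo-3-methoxy-4-[(1R)-1-methoxy-3-methylbutyl]phenoxy}-3-(hydroxymethyl)-5-methylphenol F3. MnO2 oxidation should give 2-{2-bromo-3-methoxy-4-[(1R)-1-methoxy-3-methylbutyl]phenoxy}-3-hydroxy-5-methylbenzaldehyde F4. Acetalisation with HC(OMe)3 and catalytic pyridinium p-toluenesulfonate in MeOH comes back to the route at 20.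

2. Step 10 (dianion lithiation and carboxylation). The hindered aryllithium may be quenched by proton transfer or butylated by the 1-bromobutane formed in the exchange, or carboxylation may be incomplete. The fallback sets out from 20 and replaces the organolithium by a palladium-catalysed hydroxycarbonylation: Pd(OAc)2, 4,5-bis(diphenylphosphino)-9,9-dimethylxanthene, CO, K2CO3, dioxane–H2O, 100 °C, then careful acidification. It comes back at 22, which is hydrolysed to 23 as in the route; no compound outside the compound list is made (F0).

3. Step 5 (neutral O-methylation). Alkylation of the hindered benzylic alcohol next to the ortho methoxy group may be slow and incomplete, and forcing it may bring on ester side reactions. The fallback sets out from 7 and masks the ester as its carboxylate so that a strong-base Williamson methylation can be used. LiOH in THF–H2O should give 2-{2-bromo-4-[(1R)-1-hydroxy-3-methylbutyl]-3-methoxyphenoxy}acetic acid F5. NaH and MeI in THF (the carboxylate CH2 is not deprotonated) should give 2-{2-bromo-3-methoxy-4-[(1R)-1-methoxy-3-methylbutyl]phenoxy}acetic acid F6. Esterification with MeI and KHCO3 in DMF comes back to the route at 8.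

**Further compounds**
F1 | step 9 | methyl (E)-2-oxopent-3-enoate | C/C=C/C(=O)C(=O)OC
F2 | step 9 | methyl 2-{2-bromo-3-methoxy-4-[(1R)-1-methoxy-3-methylbutyl]phenoxy}-3-hydroxy-5-methylbenzoate | COc1c([C@@H](CC(C)C)OC)ccc(Oc2c(O)cc(C)cc2C(=O)OC)c1Br
F3 | step 9 | 2-{2-bromo-3-methoxy-4-[(1R)-1-methoxy-3-methylbutyl]phenoxy}-3-(hydroxymethyl)-5-methylphenol | COc1c([C@@H](CC(C)C)OC)ccc(Oc2c(O)cc(C)cc2CO)c1Br
F4 | step 9 | 2-{2-bromo-3-methoxy-4-[(1R)-1-methoxy-3-methylbutyl]phenoxy}-3-hydroxy-5-methylbenzaldehyde | COc1c([C@@H](CC(C)C)OC)ccc(Oc2c(O)cc(C)cc2C=O)c1Br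
F0 | step 10 | none | none
F5 | step 5 | 2-{2-bromo-4-[(1R)-1-hydroxy-3-methylbutyl]-3-methoxyphenoxy}acetic acid | COc1c([C@@H](CC(C)C)O)ccc(OCC(=O)O)c1Br
F6 | step 5 | 2-{2-bromo-3-methoxy-4-[(1R)-1-methoxy-3-methylbutyl]phenoxy}acetic acid | COc1c([C@@H](CC(C)C)OC)ccc(OCC(=O)O)c1Br
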